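## Structural features

The target is a 2,8-dioxabicyclo[3.2.1]octane: a 1,3-dioxane ring (O2–C3–C4–C5–O8–C1) and a tetrahydrofuran ring (C1–C7–C6–C5–O8) that share C1, O8 and C5. C1 is a ketal carbon at the oxidation level of a carboxylic acid and carries the (3E,5S)-3,5-dimethyl-6-phenylhex-3-enyl chain; C6 and C7 are unfunctionalised methylenes. C3 (S), C4 (S) and C5 (R) are contiguous, each bears a carboxyl group and C4 also a tertiary hydroxyl, so C4 and C5 are neighbouring fully substituted carbons. C1 (S) is the fourth ring stereocentre, and a fifth (S) sits remote in the chain, allylic to a trisubstituted E alkene. The fragile points are: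
- the triacid, which is carried as esters to the end;
- C3–H, alpha to an ester and an oxygen;
- the side-chain alkene, which is sensitive to catalytic hydrogenation, carbenoids and strong acid;
- every open-chain precursor with a C5 ketone, where the C4 carboxyl is beta to the ketone and must never be released as the free acid.

The real difficulty is the C4/C5 quaternary pair together with the C1 ketal in the correct relative configuration. The key step uses the position of C1 between O2 and O8: the C1–O2 bond is brought in as an ester of the C3 hydroxyl, O8 as the carbonyl oxygen of that ester, and C5 as a carbene centre, so that only the C6–C7 unit has to be added across C1 and C5.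

## Logic of the disconnections

27 from 26. The three O–C(tert-butyl) bonds and the C4 O–Si bond are cut last. All four fall to one acid treatment, so the polar triacid appears only at the end. The forward step must spare the ketal, which is the acid-stable arrangement, and the trisubstituted alkene.

26 from 25 from 24. The C6–H and C7–H bonds go back to a C6=C7 alkene, and the alkene back to two C–S bonds. C6 and C7 carry nothing in the target, so the two-carbon partner of the key step needs activating groups that can be erased. Two sulfonyl groups make the partner electron-poor and symmetric and leave together by reductive elimination. The demands are that the reduction expels sulfinate and not a ring oxygen, and that the hydrogen donor discriminates between the strained disubstituted ring alkene and the trisubstituted chain alkene.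

24 from 21 and 22 through 23. The cuts are C5–O8, C5–C6 and C1–C7. This takes the whole bicycle back to an acyclic triester and a commercial alkene in one step. The forward step must form the ylide at the acyloxy carbonyl only, leave the chain alkene alone, and add 22 to the ylide face anti to the C4 silyloxy and C3 ester groups. Those two groups are cis on the six-membered ylide, and the target has the C6–C7 bridge on the opposite face, so the required sense is the sterically natural one.

21 from 19 through 20. The C5=N2 unit is traced to a C5 ketone. The C4 oxygen is silylated before the diazo group is made, because a free beta-hydroxy diazo ester could lose C5 by retro-aldol cleavage under base. The demand is condensation at a neopentylic ketone without loss of the silyl ether.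

19 from 18 from 6 and 17. The O–Si bond and then the C1–O2 ester bond are cut. The ester bond is the convergent joint between the core and the chain. The forward esterification must take the secondary C3 hydroxyl and not the tertiary C4 hydroxyl, under conditions mild enough for the alpha-hydroxy-beta-keto ester array.

6 from 5, 5 from 2 and 3 through 4, 2 from 1. The ketal C–O bonds and the C4–C5 bond are cut.
- Source of C3 and C4: C4 becomes the enolate carbon of a tartrate ketal and C5 arrives as an oxalyl unit, so C3 comes unchanged from the chiral pool. A check of the descriptors shows that the (2S,3S) diester 1 supplies C3 as S, and that C4 comes out correctly only if the C4–C5 bond forms anti to the C3 ester, which is the normal course for such enolates.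
- Choice of ketal: a diphenylmethylene ketal is used in place of an isopropylidene ketal. An isopropylidene ketal flanked by esters would need acid strong enough to cleave the tert-butyl esters, and the C4 acid so released would decarboxylate as a beta-keto acid. The diaryl ketal leaves by hydrogenolysis under neutral conditions.
- Symmetry: the ketal is symmetric, unlike a benzylidene acetal, so both alpha-hydrogens of 2 are equivalent and no extra stereocentre biases the enolate face.

17 from 16, 16 from 13 and 14 through 15. The C2–C3 bond of the acid is cut with transposition of the alkene. A [3,3] shift builds the trisubstituted alkene with E geometry from a carbinol whose own configuration does not matter. The demand is a chair transition state with the branched substituent equatorial.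

13 from 11 and 12, 11 from 10, 10 from 7 and 8 through 9. The carbinol C–C bond and the aryl–CH2 bond are cut. The remote stereocentre is taken from the chiral pool: the halomethyl arm of 7 becomes the benzyl arm and the ester arm becomes the alkene carbon, which gives S. The forward steps must avoid beta-elimination toward the ester during arylation and alpha-epimerisation of the aldehyde.

## Other disconnections considered

Alternative 1: The cut is the C6–C7 bond, written as a C6=C7 alkene. The dioxane ring would be made first as the ketal A1, with a vinyl group on C1 and one on C5 on the same face. The second-generation Grubbs catalyst would join the two vinyl groups and close the five-membered ring to the 6,7-didehydro trimethyl ester A2; diimide and ester hydrolysis would follow.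
- In favour: metathesis is catalytic, tolerates the free C4 hydroxyl and esters, creates no stereocentre, and gives the alkene directly without a sulfone detour.
- Against, here: all the difficult work moves into A1. The C4/C5 quaternary pair must be built with a vinyl group on C5, and C1 must be set as a ketal of a vinyl ketone with both vinyl groups cis. That ketalisation competes with conjugate addition and depends on thermodynamic control. The chain alkene is a slow but real partner for the ruthenium carbene. The final hydrolysis of three methyl esters needs base at hindered positions next to the epimerisable C3–H.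
- Comparison: on structure, the metathesis forms one bond and one ring, the chosen cascade three bonds and two rings while setting C1 and C5. On mechanism, the metathesis is the more predictable single step, and on this point it is the better. After the key step it is one operation shorter, also the better. Over the whole route the chosen plan should be shorter, because its precursor comes from a tartrate in a few steps.

Alternative 2: The cut is C3–C4. The tetrahydrofuran A3, a mixed ketal at C1 that carries a glycolate through O2 and at C5 a methyl ester and the C4 keto ester, would be treated with a lithium amide. The glycolate enolate would add to the C4 ketone in a six-membered aldol closure and give the trimethyl ester A4.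
- In favour: C6 and C7 are already saturated and all carbons are at the final oxidation level, so only ester hydrolysis remains after the key step; on this count it is the better. The ketone cannot enolise, so only one enolate can form. A wrong C3 epimer could in principle be equilibrated.
- Against, here: C3 and C4 are created together with control only from the existing ring and the enolate geometry. The aldolate can revert or open the ketal. A3 needs a C1 ketal of defined configuration cis to the C5 keto ester that survives strong base. The C5 quaternary centre must come from asymmetric synthesis and not from the chiral pool.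
- Comparison: on structure, it closes one ring and one C–C bond and sets two centres, against two rings and three bonds. On mechanism, both rely on substrate-controlled facial selectivity and are equal in that respect. The end game is shorter for A4; the route to A3 is expected to be longer than the route to 21.

Alternative 3: The cuts are C5–O8 and C1–O2. The open-chain ketone A5, with a C4–C5 epoxide, a free C3 hydroxyl and three silyloxymethyl groups, would be treated with BF3·OEt2. The ketone oxygen would open the epoxide at C5 with inversion, and the C3 hydroxyl would capture the oxocarbenium ion at C1, giving the bicyclic ketal A6.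
- In favour: inversion at C5 is stereospecific, and the epoxide can come from a reagent-controlled epoxidation; on certainty of configuration at C4/C5 it is the better. Like the chosen step it closes both rings at once, which is equal. C6 and C7 need no adjustment.
- Against, here: the three carboxyl carbons are at the alcohol level. After the cascade three silyl ethers must be removed and three primary alcohols, two of them neopentylic, oxidised to acids beside a free tertiary hydroxyl and the alkene. The Lewis acid may open the tetrasubstituted epoxide at C4 instead of C5, trigger a semipinacol shift, or remove silyl groups. A5 needs a long linear synthesis.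
- Comparison: on structure, two C–O bonds against one C–O and two C–C bonds. On mechanism, stereospecific against face-selective. On step economy, the oxidation-state corrections after A6 make it clearly longer than the three steps that follow 24.

Key step: step 12

Remark: 1 and 7 are taken as catalogue compounds (the di-tert-butyl ester of D-tartaric acid and the bromide corresponding to methyl (S)-3-hydroxy-2-methylpropanoate, same spatial arrangement); 24 is written as one of the two trans-6,7 isomers that step 12 can form, and both converge in step 13.

## Steps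

Step 1
Reactants: 1 di-tert-butyl D-tartrate
Product: 2 di-tert-butyl (4S,5S)-2,2-diphenyl-1,3-dioxolane-4,5-dicarboxylate
Conditions: Ph2C(OMe)2 (1.3 equiv), CSA (5 mol %), toluene, 60 °C, reduced pressure (MeOH removed)
Reagents that add atoms: dimethoxydiphenylmethane, COC(OC)(c1ccccc1)c1ccccc1
Why: Acid-catalysed transketalisation of a 1,2-diol; the diaryl oxocarbenium ion forms easily, removal of methanol drives the exchange and the moderate temperature spares the tert-butyl esters. No stereocentre is touched and the symmetric ketal keeps both ester alpha-hydrogens equivalent.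

Step 2
Reactants: 2 di-tert-butyl (4S,5S)-2,2-diphenyl-1,3-dioxolane-4,5-dicarboxylate; 3 tert-butyl chlorooxoacetate
Product: 5 di-tert-butyl (4S,5S)-4-(2-tert-butoxy-2-oxoacetyl)-2,2-diphenyl-1,3-dioxolane-4,5-dicarboxylate, via lithium enolate 4 (not isolated)
Conditions: LiN(iPr)2 (1.05 equiv), THF/DMPU, −78 °C; then cannulated into 3 (2 equiv), THF, −78 °C
Reagents that add atoms: tert-butyl chlorooxoacetate, CC(C)(C)OC(=O)C(=O)Cl
Why: C-acylation of an ester enolate by an acid chloride (crossed Claisen type); the dioxolane holds the beta C–O bond out of alignment with the enolate, which suppresses beta-elimination, and the product ketone is non-enolisable. The acyl group enters the enolate face anti to the neighbouring C3 ester, which sets C4 in the configuration of the target.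

Step 3
Reactants: 5 di-tert-butyl (4S,5S)-4-(2-tert-butoxy-2-oxoacetyl)-2,2-diphenyl-1,3-dioxolane-4,5-dicarboxylate
Product: 6 tri-tert-butyl (1S,2S)-1,2-dihydroxy-3-oxopropane-1,2,3-tricarboxylate
Conditions: H2 (1 atm), Pd(OH)2/C, EtOAc, rt
Reagents that add atoms: none
Why: Hydrogenolysis of the two doubly benzylic C–O bonds (benzhydryl-ether type cleavage) releases the diol and diphenylmethane under neutral conditions. The tert-butyl esters and the hindered aliphatic keto ester should not react at 1 atm.

Step 4
Reactants: 7 methyl (R)-3-bromo-2-methylpropanoate; 8 iodobenzene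
Product: 10 methyl (S)-2-methyl-3-phenylpropanoate, via alkylzinc bromide 9 (not isolated)
Conditions: Zn dust (1.5 equiv), I2 (5 mol %), DMA, 70 °C; then 8, Pd(OAc)2 (2 mol %), SPhos (4 mol %), rt
Reagents that add atoms: iodobenzene, Ic1ccccc1
Why: Zinc insertion into the primary C–Br bond and Negishi coupling (oxidative addition of 8 to zerovalent palladium, transmetallation, reductive elimination). The stereocentre is beta to zinc and not involved, and the neutral organozinc avoids the elimination to a methacrylate that a basic phenyl nucleophile would cause.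

Step 5
Reactants: 10 methyl (S)-2-methyl-3-phenylpropanoate
Product: 11 (S)-2-methyl-3-phenylpropanal
Conditions: iBu2AlH (1.05 equiv), CH2Cl2, −78 °C; MeOH, then aq. potassium sodium tartrate
Reagents that add atoms: none
Why: Partial reduction of an ester; the aluminium hemiacetal is stable at −78 °C and releases the aldehyde only on work-up, which limits over-reduction. The aldehyde is used at once without chromatography to avoid alpha-epimerisation.

Step 6
Reactants: 11 (S)-2-methyl-3-phenylpropanal; 12 isopropenylmagnesium bromide
Product: 13 (3RS,4S)-2,4-dimethyl-5-phenylpent-1-en-3-ol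
Conditions: 12 (1.3 equiv), THF, −78 → 0 °C; aq. NH4Cl
Reagents that add atoms: isopropenylmagnesium bromide, CC(=C)[Mg]Br
Why: Grignard addition to an aldehyde; addition at low temperature outruns enolisation, so the methyl-bearing centre is kept. The new carbinol centre forms as a mixture, which does not matter because step 7 destroys it.

Step 7
Reactants: 13 (3RS,4S)-2,4-dimethyl-5-phenylpent-1-en-3-ol; 14 triethyl orthoacetate
Product: 16 ethyl (4E,6S)-4,6-dimethyl-7-phenylhept-4-enoate, via allyl ketene acetal 15 (not isolated)
Conditions: 14 (6 equiv), EtCO2H (cat.), 140 °C, EtOH distilled off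
Reagents that add atoms: triethyl orthoacetate, CCOC(C)(OCC)OCC
Why: Johnson–Claisen rearrangement: orthoester exchange and loss of ethanol give the ketene acetal, which rearranges through a chair with the CH(CH3)CH2Ph group equatorial (the axial arrangement suffers a 1,3-diaxial clash with the ethoxy group), so the trisubstituted alkene forms E. The stereocentre next to the carbinol carbon is a spectator.

Step 8
Reactants: 16 ethyl (4E,6S)-4,6-dimethyl-7-phenylhept-4-enoate
Product: 17 (4E,6S)-4,6-dimethyl-7-phenylhept-4-enoic acid
Conditions: LiOH, THF/MeOH/H2O, rt; then 1 M HCl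
Reagents that add atoms: lithium hydroxide, [Li+].[OH-]
Why: Saponification of an unhindered ethyl ester; the allylic stereocentre is not acidic and the alkene is inert to aqueous base.

Step 9
Reactants: 6 tri-tert-butyl (1S,2S)-1,2-dihydroxy-3-oxopropane-1,2,3-tricarboxylate; 17 (4E,6S)-4,6-dimethyl-7-phenylhept-4-enoic acid
Product: 18 tri-tert-butyl (1S,2S)-1-{[(4E,6S)-4,6-dimethyl-7-phenylhept-4-enoyl]oxy}-2-hydroxy-3-oxopropane-1,2,3-tricarboxylate
Conditions: DCC (1.2 equiv), DMAP (10 mol %), CH2Cl2, 0 °C → rt
Reagents that add atoms: none
Why: Steglich esterification; the secondary C3 hydroxyl is acylated, the tertiary C4 hydroxyl between two carbonyl-bearing carbons is not. The nearly neutral medium avoids retro-Claisen cleavage of the C4–C5 bond.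

Step 10
Reactants: 18 tri-tert-butyl (1S,2S)-1-{[(4E,6S)-4,6-dimethyl-7-phenylhept-4-enoyl]oxy}-2-hydroxy-3-oxopropane-1,2,3-tricarboxylate
Product: 19 tri-tert-butyl (1S,2S)-1-{[(4E,6S)-4,6-dimethyl-7-phenylhept-4-enoyl]oxy}-3-oxo-2-[(trimethylsilyl)oxy]propane-1,2,3-tricarboxylate
Conditions: Me3SiOTf (1.3 equiv), 2,6-lutidine, CH2Cl2, −78 °C; aq. NaHCO3 (cold)
Reagents that add atoms: trimethylsilyl trifluoromethanesulfonate, C[Si](C)(C)OS(=O)(=O)C(F)(F)F
Why: Silylation of a tertiary alcohol with a silyl triflate and a hindered pyridine base; at −78 °C and near-stoichiometric loading the hydroxyl consumes the reagent long before a tert-butyl ester can be attacked. The silyl ether prevents retro-aldol loss of C5 in step 11 and later shields one face of the ylide.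

Step 11
Reactants: 19 tri-tert-butyl (1S,2S)-1-{[(4E,6S)-4,6-dimethyl-7-phenylhept-4-enoyl]oxy}-3-oxo-2-[(trimethylsilyl)oxy]propane-1,2,3-tricarboxylate
Product: 21 tri-tert-butyl (1S,2R)-3-diazo-1-{[(4E,6S)-4,6-dimethyl-7-phenylhept-4-enoyl]oxy}-2-[(trimethylsilyl)oxy]propane-1,2,3-tricarboxylate, via tosylhydrazone 20 (not isolated)
Conditions: TsNHNH2 (1.2 equiv), 4 Å MS, THF, 50 °C; then DBU (1.5 equiv), 0 °C → rt
Reagents that add atoms: 4-methylbenzenesulfonohydrazide, Cc1ccc(cc1)S(=O)(=O)NN
Why: Condensation of the electrophilic alpha-keto ester with the sulfonyl hydrazide, then base-induced loss of sulfinate from the hydrazone anion (Bamford–Stevens type), which stops at the acceptor-stabilised diazo ester. C3 and C4 are not touched; the change of the C4 descriptor to R is only a change of priorities.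

Step 12
Reactants: 21 tri-tert-butyl (1S,2R)-3-diazo-1-{[(4E,6S)-4,6-dimethyl-7-phenylhept-4-enoyl]oxy}-2-[(trimethylsilyl)oxy]propane-1,2,3-tricarboxylate; 22 (E)-1,2-bis(phenylsulfonyl)ethene
Product: 24 tri-tert-butyl (1S,3S,4S,5R,6S,7S)-1-[(3E,5S)-3,5-dimethyl-6-phenylhex-3-en-1-yl]-6,7-bis(phenylsulfonyl)-4-[(trimethylsilyl)oxy]-2,8-dioxabicyclo[3.2.1]octane-3,4,5-tricarboxylate, via carbonyl ylide 23 (not isolated)
Conditions: Rh2(OAc)4 (5 mol %), 22 (3 equiv), PhCF3, 80 °C, 21 added over 2 h
Reagents that add atoms: (E)-1,2-bis(phenylsulfonyl)ethene, O=S(=O)(/C=C/S(=O)(=O)c1ccccc1)c1ccccc1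
Why: Rh2(OAc)4 removes N2 from 21 and gives an electrophilic divalent rhodium carbenoid at C5; the carbonyl oxygen of the C3 acyloxy group attacks it in a six-membered closure (C5–O8), which releases the catalyst and closes the 1,3-dioxane ring as the carbonyl ylide 23. The closest known reaction type is the dirhodium-catalysed tandem carbonyl ylide formation and 1,3-dipolar cycloaddition of diazo esters that carry a tethered ester carbonyl, with electron-poor pi bonds as partners. The ester-stabilised, electron-rich ylide adds 22 in a concerted suprafacial [3+2] cycloaddition (C5–C6 and C1–C7), which closes the tetrahydrofuran ring by bridging C1 and C5 of the dioxane. C1 and C5 are set together by the ylide face that is attacked: in the half-chair with both C3 and C4 ester groups pseudo-equatorial the C4 silyloxy group is pseudo-axial and, with the cis C3 ester, blocks one face, so the alkene adds to the other face and the bridge ends anti to them as in the target. C6 and C7 follow from the E geometry of 22 and are erased in step 13, and because 22 is symmetric there is no regiochemical question. The step needs ylide formation at the acyloxy carbonyl and not at a tert-butyl ester carbonyl (those would give four- or five-membered ylides and are sterically shielded), no attack of the carbenoid on the remote chain alkene (a medium ring would be required), and capture of the ylide before proton transfer from the C1 alpha-methylene; excess 22 and slow addition of 21 serve the last point.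

Step 13
Reactants: 24 tri-tert-butyl (1S,3S,4S,5R,6S,7S)-1-[(3E,5S)-3,5-dimethyl-6-phenylhex-3-en-1-yl]-6,7-bis(phenylsulfonyl)-4-[(trimethylsilyl)oxy]-2,8-dioxabicyclo[3.2.1]octane-3,4,5-tricarboxylate
Product: 25 tri-tert-butyl (1S,3S,4S,5R)-1-[(3E,5S)-3,5-dimethyl-6-phenylhex-3-en-1-yl]-4-[(trimethylsilyl)oxy]-2,8-dioxabicyclo[3.2.1]oct-6-ene-3,4,5-tricarboxylate
Conditions: 6% Na(Hg), Na2HPO4, MeOH/THF, −20 °C
Reagents that add atoms: none
Why: Reductive elimination of a vicinal bis-sulfone: electron transfer cleaves one C–S bond and the beta-sulfonyl radical or anion expels the second sulfinate, a far better leaving group than the ring oxygens, so the C6=C7 alkene forms whatever the configuration at C6 and C7. The phosphate buffer keeps the medium from turning basic.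

Step 14
Reactants: 25 tri-tert-butyl (1S,3S,4S,5R)-1-[(3E,5S)-3,5-dimethyl-6-phenylhex-3-en-1-yl]-4-[(trimethylsilyl)oxy]-2,8-dioxabicyclo[3.2.1]oct-6-ene-3,4,5-tricarboxylate
Product: 26 tri-tert-butyl (1S,3S,4S,5R)-1-[(3E,5S)-3,5-dimethyl-6-phenylhex-3-en-1-yl]-4-[(trimethylsilyl)oxy]-2,8-dioxabicyclo[3.2.1]octane-3,4,5-tricarboxylate
Conditions: 2-nitrobenzenesulfonylhydrazide (excess), Et3N, CH2Cl2, rt
Reagents that add atoms: none
Why: Diimide reduction: concerted syn transfer of two hydrogens, fastest to strained 1,2-disubstituted alkenes, so the bicyclic C6=C7 bond should react well before the trisubstituted chain alkene. No metal is present that could isomerise the chain alkene.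

Step 15
Reactants: 26 tri-tert-butyl (1S,3S,4S,5R)-1-[(3E,5S)-3,5-dimethyl-6-phenylhex-3-en-1-yl]-4-[(trimethylsilyl)oxy]-2,8-dioxabicyclo[3.2.1]octane-3,4,5-tricarboxylate
Product: 27 (1S,3S,4S,5R)-1-[(3E,5S)-3,5-dimethyl-6-phenylhex-3-en-1-yl]-4-hydroxy-2,8-dioxabicyclo[3.2.1]octane-3,4,5-tricarboxylic acid
Conditions: CF3CO2H/CH2Cl2 (1:3), rt; evaporation
Reagents that add atoms: none
Why: Acidolysis: the tert-butyl esters ionise to the tert-butyl cation, lost as isobutene, and the silyl ether is cleaved in the same medium. The bicyclic ketal is the acid-stable arrangement and the trisubstituted alkene should survive a short exposure at room temperature.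

## Compound list

1 | di-tert-butyl D-tartrate, (2S,3S) | CC(C)(C)OC(=O)[C@@H](O)[C@H](O)C(=O)OC(C)(C)C | starting material
2 | di-tert-butyl (4S,5S)-2,2-diphenyl-1,3-dioxolane-4,5-dicarboxylate | CC(C)(C)OC(=O)[C@H]1OC(c2ccccc2)(c2ccccc2)O[C@@H]1C(=O)OC(C)(C)C | intermediate
3 | tert-butyl chlorooxoacetate | CC(C)(C)OC(=O)C(=O)Cl | starting material
4 | lithium enolate of 2 (one ester deprotonated, the other stereocentre intact) | CC(C)(C)OC(=O)[C@H]1OC(c2ccccc2)(c2ccccc2)OC1=C([O-])OC(C)(C)C.[Li+] | intermediate
5 | di-tert-butyl (4S,5S)-4-(2-tert-butoxy-2-oxoacetyl)-2,2-diphenyl-1,3-dioxolane-4,5-dicarboxylate | CC(C)(C)OC(=O)[C@H]1OC(c2ccccc2)(c2ccccc2)O[C@]1(C(=O)OC(C)(C)C)C(=O)C(=O)OC(C)(C)C | intermediate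
6 | tri-tert-butyl (1S,2S)-1,2-dihydroxy-3-oxopropane-1,2,3-tricarboxylate | CC(C)(C)OC(=O)[C@@H](O)[C@@](O)(C(=O)OC(C)(C)C)C(=O)C(=O)OC(C)(C)C | intermediate
7 | methyl (R)-3-bromo-2-methylpropanoate | COC(=O)[C@@H](C)CBr | starting material
8 | iodobenzene | Ic1ccccc1 | starting material
9 | [(2R)-3-methoxy-2-methyl-3-oxopropyl]zinc bromide | COC(=O)[C@@H](C)C[Zn]Br | intermediate
10 | methyl (S)-2-methyl-3-phenylpropanoate | COC(=O)[C@@H](C)Cc1ccccc1 | intermediate
11 | (S)-2-methyl-3-phenylpropanal | O=C[C@@H](C)Cc1ccccc1 | intermediate
12 | isopropenylmagnesium bromide | CC(=C)[Mg]Br | starting material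
13 | (3RS,4S)-2,4-dimethyl-5-phenylpent-1-en-3-ol | C=C(C)C(O)[C@@H](C)Cc1ccccc1 | intermediate
14 | triethyl orthoacetate | CCOC(C)(OCC)OCC | starting material
15 | (4S)-3-[(1-ethoxyethenyl)oxy]-2,4-dimethyl-5-phenylpent-1-ene (C3 epimers) | C=C(OCC)OC(C(C)=C)[C@@H](C)Cc1ccccc1 | intermediate
16 | ethyl (4E,6S)-4,6-dimethyl-7-phenylhept-4-enoate | CCOC(=O)CC/C(C)=C/[C@@H](C)Cc1ccccc1 | intermediate
17 | (4E,6S)-4,6-dimethyl-7-phenylhept-4-enoic acid | OC(=O)CC/C(C)=C/[C@@H](C)Cc1ccccc1 | intermediate
18 | tri-tert-butyl (1S,2S)-1-{[(4E,6S)-4,6-dimethyl-7-phenylhept-4-enoyl]oxy}-2-hydroxy-3-oxopropane-1,2,3-tricarboxylate | C/C(=C\[C@@H](C)Cc1ccccc1)CCC(=O)O[C@H](C(=O)OC(C)(C)C)[C@@](O)(C(=O)OC(C)(C)C)C(=O)C(=O)OC(C)(C)C | intermediate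
19 | tri-tert-butyl (1S,2S)-1-{[(4E,6S)-4,6-dimethyl-7-phenylhept-4-enoyl]oxy}-3-oxo-2-[(trimethylsilyl)oxy]propane-1,2,3-tricarboxylate | C/C(=C\[C@@H](C)Cc1ccccc1)CCC(=O)O[C@H](C(=O)OC(C)(C)C)[C@@](O[Si](C)(C)C)(C(=O)OC(C)(C)C)C(=O)C(=O)OC(C)(C)C | intermediate
20 | C5 tosylhydrazone of 19 (C=N isomers), (1S,2R) | C/C(=C\[C@@H](C)Cc1ccccc1)CCC(=O)O[C@H](C(=O)OC(C)(C)C)[C@@](O[Si](C)(C)C)(C(=O)OC(C)(C)C)C(=NNS(=O)(=O)c1ccc(C)cc1)C(=O)OC(C)(C)C | intermediate
21 | tri-tert-butyl (1S,2R)-3-diazo-1-{[(4E,6S)-4,6-dimethyl-7-phenylhept-4-enoyl]oxy}-2-[(trimethylsilyl)oxy]propane-1,2,3-tricarboxylate | C/C(=C\[C@@H](C)Cc1ccccc1)CCC(=O)O[C@H](C(=O)OC(C)(C)C)[C@@](O[Si](C)(C)C)(C(=O)OC(C)(C)C)C(=[N+]=[N-])C(=O)OC(C)(C)C | intermediate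
22 | (E)-1,2-bis(phenylsulfonyl)ethene | O=S(=O)(/C=C/S(=O)(=O)c1ccccc1)c1ccccc1 | starting material
23 | six-membered carbonyl ylide (C5 carbanion, O8 oxonium, C1=O8; C3 and C4 as in 21) | C/C(=C\[C@@H](C)Cc1ccccc1)CCC1=[O+][C-](C(=O)OC(C)(C)C)[C@](O[Si](C)(C)C)(C(=O)OC(C)(C)C)[C@@H](C(=O)OC(C)(C)C)O1 | intermediate
24 | tri-tert-butyl (1S,3S,4S,5R,6S,7S)-1-[(3E,5S)-3,5-dimethyl-6-phenylhex-3-en-1-yl]-6,7-bis(phenylsulfonyl)-4-[(trimethylsilyl)oxy]-2,8-dioxabicyclo[3.2.1]octane-3,4,5-tricarboxylate | C/C(=C\[C@@H](C)Cc1ccccc1)CC[C@@]12[C@H](S(=O)(=O)c3ccccc3)[C@@H](S(=O)(=O)c3ccccc3)[C@@](C(=O)OC(C)(C)C)(O1)[C@](O[Si](C)(C)C)(C(=O)OC(C)(C)C)[C@@H](C(=O)OC(C)(C)C)O2 | intermediate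
25 | tri-tert-butyl (1S,3S,4S,5R)-1-[(3E,5S)-3,5-dimethyl-6-phenylhex-3-en-1-yl]-4-[(trimethylsilyl)oxy]-2,8-dioxabicyclo[3.2.1]oct-6-ene-3,4,5-tricarboxylate | C/C(=C\[C@@H](C)Cc1ccccc1)CC[C@@]12C=C[C@@](C(=O)OC(C)(C)C)(O1)[C@](O[Si](C)(C)C)(C(=O)OC(C)(C)C)[C@@H](C(=O)OC(C)(C)C)O2 | intermediate
26 | tri-tert-butyl (1S,3S,4S,5R)-1-[(3E,5S)-3,5-dimethyl-6-phenylhex-3-en-1-yl]-4-[(trimethylsilyl)oxy]-2,8-dioxabicyclo[3.2.1]octane-3,4,5-tricarboxylate | C/C(=C\[C@@H](C)Cc1ccccc1)CC[C@@]12CC[C@@](C(=O)OC(C)(C)C)(O1)[C@](O[Si](C)(C)C)(C(=O)OC(C)(C)C)[C@@H](C(=O)OC(C)(C)C)O2 | intermediate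
27 | (1S,3S,4S,5R)-1-[(3E,5S)-3,5-dimethyl-6-phenylhex-3-en-1-yl]-4-hydroxy-2,8-dioxabicyclo[3.2.1]octane-3,4,5-tricarboxylic acid | C/C(=C\[C@@H](C)Cc1ccccc1)CC[C@@]12CC[C@@](C(=O)O)(O1)[C@](O)(C(=O)O)[C@@H](C(=O)O)O2 | target

## Step count and risks

Total: 15 steps. Longest linear sequence: 12 steps (7 to 27 through steps 4–8 and 9–15); the core branch from 1 takes 10.

Step 12 (key step). The most likely failure is slow interception of the ylide by the hindered 1,2-disubstituted alkene, which leaves time for proton transfer within the ylide or for carbenoid dimerisation; incomplete facial discrimination is the second concern. The fallback sets out from 21. The same Rh2(OAc)4 cascade is run with phenyl vinyl sulfone, a less hindered monosubstituted acceptor, and should give the 7-(phenylsulfonyl) cycloadduct F1; regio- and C7-isomers converge. Reductive desulfonylation with Na(Hg) and Na2HPO4 in MeOH then removes the single sulfonyl group and returns to the route at 26, so that steps 13 and 14 are not needed.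

Step 2. O-acylation of the crowded, fully substituted enolate, decay of the enolate by beta-elimination before it is acylated, or incomplete anti selectivity may lower the amount of 5. The fallback sets out from 2, with 1 as reagent source. Cleavage of 1 with NaIO4 gives tert-butyl glyoxylate F2. Enolate 4 adds to this aldehyde at −78 °C, at carbon only, to give the C5 carbinol F3. Dess–Martin periodinane oxidises F3, and the route is rejoined at 5.

Step 3. Concurrent reduction of the activated C5 ketone, or stalling of the hydrogenolysis at the crowded ketal, is possible. The fallback sets out from 5 and replaces reductive by solvolytic cleavage: 80% aqueous AcOH at 50 °C, which relies on the diaryl-stabilised oxocarbenium ion and should still spare the tert-butyl esters. It returns at 6 and forms no new compound (F0).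

Step 11. Condensation at the neopentylic ketone may be slow, with loss of the silyl ether or base-induced cleavage of the C4–C5 bond on prolonged treatment. The fallback sets out from 19. Hydrazine hydrate, which is smaller and more nucleophilic, with a trace of AcOH in THF/EtOH at 0 °C should give the N-unsubstituted hydrazone F4. Dehydrogenation with MnO2 in CH2Cl2 gives the diazo ester, and the route is rejoined at 21.

Step 13. Over-reduction, or expulsion of a ring oxygen from an alpha-sulfonyl carbanion with opening of the ketal, may compete with loss of the second sulfinate. The fallback sets out from 24. DBU in CH2Cl2 removes one sulfinate by an E1cB path and gives the vinyl sulfone F5 (the 6-sulfonyl isomer is drawn; the 7-isomer behaves alike). NaBH4 in THF/EtOH reduces it by conjugate hydride addition to the saturated monosulfone F6. SmI2 in THF/DMPU with MeOH cleaves the remaining C–S bond and returns to the route at 26, which also removes the need for step 14.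

## Further compounds

F1 | step 12 | 7-(phenylsulfonyl) analogue of 26 (C1, C3, C4, C5 as in 26; C7 epimers) | C/C(=C\[C@@H](C)Cc1ccccc1)CC[C@@]12C(S(=O)(=O)c3ccccc3)C[C@@](C(=O)OC(C)(C)C)(O1)[C@](O[Si](C)(C)C)(C(=O)OC(C)(C)C)[C@@H](C(=O)OC(C)(C)C)O2
F2 | step 2 | tert-butyl glyoxylate | O=CC(=O)OC(C)(C)C
F3 | step 2 | C5 carbinol corresponding to 5 (dioxolane centres as in 5; carbinol epimers) | CC(C)(C)OC(=O)[C@H]1OC(c2ccccc2)(c2ccccc2)O[C@]1(C(=O)OC(C)(C)C)C(O)C(=O)OC(C)(C)C
F0 | step 3 | none | none
F4 | step 11 | N-unsubstituted C5 hydrazone of 19 (C=N isomers) | C/C(=C\[C@@H](C)Cc1ccccc1)CCC(=O)O[C@H](C(=O)OC(C)(C)C)[C@@](O[Si](C)(C)C)(C(=O)OC(C)(C)C)C(=NN)C(=O)OC(C)(C)C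
F5 | step 13 | 6-(phenylsulfonyl) analogue of 25 (vinyl sulfone) | C/C(=C\[C@@H](C)Cc1ccccc1)CC[C@@]12C=C(S(=O)(=O)c3ccccc3)[C@@](C(=O)OC(C)(C)C)(O1)[C@](O[Si](C)(C)C)(C(=O)OC(C)(C)C)[C@@H](C(=O)OC(C)(C)C)O2
F6 | step 13 | 6-(phenylsulfonyl) analogue of 26 (C6 epimers) | C/C(=C\[C@@H](C)Cc1ccccc1)CC[C@@]12CC(S(=O)(=O)c3ccccc3)[C@@](C(=O)OC(C)(C)C)(O1)[C@](O[Si](C)(C)C)(C(=O)OC(C)(C)C)[C@@H](C(=O)OC(C)(C)C)O2
A1 | alternative 1 | 1,3-dioxane ketal with vinyl groups on C1 and C5, trimethyl ester (C1, C3, C4, C5 as in 27) | C/C(=C\[C@@H](C)Cc1ccccc1)CC[C@@]1(C=C)O[C@@](C=C)(C(=O)OC)[C@](O)(C(=O)OC)[C@@H](C(=O)OC)O1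
A2 | alternative 1 | 6,7-didehydro trimethyl ester of 27 | C/C(=C\[C@@H](C)Cc1ccccc1)CC[C@@]12C=C[C@@](C(=O)OC)(O1)[C@](O)(C(=O)OC)[C@@H](C(=O)OC)O2
A3 | alternative 2 | tetrahydrofuran with C1 O-glycolate ketal, C5 methyl ester and C4 keto ester | C/C(=C\[C@@H](C)Cc1ccccc1)CC[C@@]1(OCC(=O)OC)CC[C@](C(=O)OC)(C(=O)C(=O)OC)O1
A4 | alternative 2 | trimethyl ester of 27 | C/C(=C\[C@@H](C)Cc1ccccc1)CC[C@@]12CC[C@@](C(=O)OC)(O1)[C@](O)(C(=O)OC)[C@@H](C(=O)OC)O2
A5 | alternative 3 | open-chain C1 ketone with C4–C5 epoxide, free C3 hydroxyl and three tert-butyldimethylsilyloxymethyl groups | C/C(=C\[C@@H](C)Cc1ccccc1)CCC(=O)CC[C@]1(CO[Si](C)(C)C(C)(C)C)O[C@@]1(CO[Si](C)(C)C(C)(C)C)[C@H](O)CO[Si](C)(C)C(C)(C)C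
A6 | alternative 3 | bicyclic ketal with three silyloxymethyl groups and free C4 hydroxyl | C/C(=C\[C@@H](C)Cc1ccccc1)CC[C@@]12CC[C@@](CO[Si](C)(C)C(C)(C)C)(O1)[C@](O)(CO[Si](C)(C)C(C)(C)C)[C@@H](CO[Si](C)(C)C(C)(C)C)O2
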